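**Retrosynthetic overview**
1. Target 21 ⇐ C7 carbinol 19 (oxidation and α,β-dehydrogenation last); the two esters go on one at a time, and each carbinol (C1, C3) is set by a reagent-controlled CBS reduction.
2. Seven-membered ring ⇐ C3–C4 bond: hydrogen-atom-transfer radical cyclisation of a C5 isopropylidene onto a nitrile hung from C11 (sets C5, makes quaternary C4).
3. Bicyclo[3.1.1]heptan-7-one core (cyclobutane C5–C6–C11–C10) ⇐ semipinacol ring expansion of an epoxidised silyloxy vinylcyclopropane: 1,2-shift of C11 from C5 to C6 (cyclopropane → cyclobutanone).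
4. Cyclopropane ⇐ Rh carbenoid from methyl 2-diazopropanoate plus the kinetic silyl dienol ether of (R)-5-methylcyclohex-2-enone; its methyl steers the face and is erased in the last step.
5. Ring order: six-membered ring (bought) → cyclopropane → cyclobutane (ring expansion) → seven-membered ring.

Assumption: (R)-5-methylcyclohex-2-en-1-one (8 non-hydrogen atoms) is taken to be a catalogue compound.
Numbering used in the text (skeleton numbering, order of the target SMILES): C1 (CH–O-tiglate), C2 (CH2), C3 (CH–O-isovalerate), C4 (CMe2), C5 and C6 (cyclobutane CH), C7 (C=O), C8 (=CH), C9 (=C–Me), C10 (cyclobutane CH), C11 (quaternary C–Me). Systematic names of the tricycles use tricyclo[5.4.0.0^2,8]undecane locants (C1 = 3, C3 = 5, C4 = 6, C7 = 11, C9 = 9, C11 = 2). TBS = tert-butyldimethylsilyl.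

**Step 1**
Reactants: 1 methyl DL-alaninate hydrochloride
Product: 3 methyl 2-diazopropanoate, via methyl alaninate 2 (not isolated)
Conditions: Et3N, CHCl3, rt; then isoamyl nitrite, AcOH (cat.), reflux
Reagents that add atoms: isoamyl nitrite CC(C)CCON=O
Why: Aprotic diazotisation of an α-amino ester, in which the α-acyl diazonium ion loses its α-proton faster than nitrogen and gives the α-diazo ester; the stereocentre is given up on purpose.

**Step 2**
Reactants: 4 (R)-5-methylcyclohex-2-en-1-one
Product: 5 tert-butyldimethyl{[(3R)-3-methylcyclohexa-1,5-dien-1-yl]oxy}silane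
Conditions: TBSOTf, Et3N, CH2Cl2, 0 °C
Reagents that add atoms: tert-butyldimethylsilyl triflate CC(C)(C)[Si](C)(C)OS(=O)(=O)C(F)(F)F
Why: Soft enolisation and O-silylation at the α′ methylene (C10) gives the cross-conjugated 2-silyloxy diene (kinetic silyl dienol ether formation); the C9 stereocentre is untouched.

**Step 3**
Reactants: 5 tert-butyldimethyl{[(3R)-3-methylcyclohexa-1,5-dien-1-yl]oxy}silane; 3 methyl 2-diazopropanoate
Product: 6 methyl (5R)-1-(tert-butyldimethylsilyloxy)-5,7-dimethylbicyclo[4.1.0]hept-2-ene-7-carboxylate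
Conditions: Rh2(O2CCPh3)4 (1 mol%), CH2Cl2, −78 °C, slow addition of 3
Reagents that add atoms: none
Why: Rh-carbenoid cyclopropanation of the electron-rich silyl enol ether bond C5=C10 (donor–acceptor cyclopropane synthesis), where the carbenoid comes in anti to the neighbouring C9 methyl (sets C5 and C10), the ester takes the exo position and the methyl the endo one (sets C11), and the bulky triphenylacetate ligands hold back β-hydride migration.

**Step 4**
Reactants: 6 methyl (5R)-1-(tert-butyldimethylsilyloxy)-5,7-dimethylbicyclo[4.1.0]hept-2-ene-7-carboxylate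
Product: 8 methyl (4R)-2-(tert-butyldimethylsilyloxy)-4,6-dimethyl-7-oxobicyclo[3.1.1]heptane-6-carboxylate, via epoxide 7 (not isolated)
Conditions: DMDO (acetone), CH2Cl2, −78 → −40 °C; then TBSOTf (10 mol%), −78 °C
Reagents that add atoms: dimethyldioxirane CC1(C)OO1
Why: Proposed new method: an epoxide-triggered semipinacol ring expansion (cyclopropyl silyl ether → cyclobutanone) that turns the fused bicyclo[4.1.0]heptene into the bridged bicyclo[3.1.1]heptan-7-one; DMDO epoxidises C6=C7 anti to the cyclopropane, the silyl triflate opens the epoxide at C6 while the C5–C11 σ-bond, pushed by the silyloxy oxygen and antiperiplanar to the C6–O bond, shifts from C5 to C6 with inversion at C6 and retention at C11 (the in-plane C5–C10 bond cannot align, so only C11 moves), and the oxocarbenium ion returns its silyl group to the triflate, which leaves the silyl on the C7 oxygen; this sets C6, keeps C10 and C11, and places the C11 ester on the side of the new C5 ketone; the closest known reaction types are the epoxidation- or halonium-induced ring expansion of 1-alkenylcyclopropanols to 2-substituted cyclobutanones and the Lewis-acid rearrangement of 2,3-epoxy silyl ethers, neither shown on a fused donor–acceptor cyclopropane to give a bridged cyclobutanone.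

**Step 5**
Reactants: 8 methyl (4R)-2-(tert-butyldimethylsilyloxy)-4,6-dimethyl-7-oxobicyclo[3.1.1]heptane-6-carboxylate
Product: 9 methyl (4R)-2-(tert-butyldimethylsilyloxy)-4,6-dimethyl-7-(propan-2-ylidene)bicyclo[3.1.1]heptane-6-carboxylate
Conditions: i-PrPPh3I, n-BuLi, THF, 0 °C; then 8, 0 → 50 °C
Reagents that add atoms: isopropyltriphenylphosphonium iodide CC(C)[P+](c1ccccc1)(c1ccccc1)c1ccccc1.[I-]
Why: Wittig olefination of the strained, non-enolisable cyclobutanone, which is far more electrophilic than the hindered ester; no stereocentre is formed.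

**Step 6**
Reactants: 9 methyl (4R)-2-(tert-butyldimethylsilyloxy)-4,6-dimethyl-7-(propan-2-ylidene)bicyclo[3.1.1]heptane-6-carboxylate
Product: 10 3-[(4R)-2-(tert-butyldimethylsilyloxy)-4,6-dimethyl-7-(propan-2-ylidene)bicyclo[3.1.1]heptan-6-yl]-3-oxopropanenitrile
Conditions: MeCN, n-BuLi, THF, −78 °C; then 9, −78 → 0 °C; aq. HCl work-up
Reagents that add atoms: acetonitrile CC#N
Why: Claisen-type acylation of lithiated acetonitrile by the methyl ester gives the β-ketonitrile (C1–C2–C3), whose enolate protects it from a second addition.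

**Step 7**
Reactants: 10 3-[(4R)-2-(tert-butyldimethylsilyloxy)-4,6-dimethyl-7-(propan-2-ylidene)bicyclo[3.1.1]heptan-6-yl]-3-oxopropanenitrile
Product: 11 (3R)-3-[(4R)-2-(tert-butyldimethylsilyloxy)-4,6-dimethyl-7-(propan-2-ylidene)bicyclo[3.1.1]heptan-6-yl]-3-hydroxypropanenitrile
Conditions: (S)-2-methyl-CBS-oxazaborolidine (20 mol%), catecholborane, toluene, −78 °C; then MeOH, H2O
Reagents that add atoms: none
Why: Corey–Bakshi–Shibata reduction, in which the oxazaborolidine tells the quaternary C11 (large) from CH2CN (small) and so sets C1 (R) by reagent control; catecholborane leaves the tetrasubstituted alkene alone.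

**Step 8**
Reactants: 11 (3R)-3-[(4R)-2-(tert-butyldimethylsilyloxy)-4,6-dimethyl-7-(propan-2-ylidene)bicyclo[3.1.1]heptan-6-yl]-3-hydroxypropanenitrile
Product: 13 11-(tert-butyldimethylsilyloxy)-3-hydroxy-2,6,6,9-tetramethyltricyclo[5.4.0.0^2,8]undecan-5-one, via ketimine 12 (not isolated)
Conditions: Fe(acac)3 (30 mol%), PhSiH3, EtOH, 60 °C; then aq. citric acid, rt
Reagents that add atoms: water O
Why: Proposed new method: an iron-hydride hydrogen-atom transfer (Mukaiyama-type HAT) puts H on C5 of the tetrasubstituted alkene from the face of the three-carbon bridge (the other face is blocked by the axial C11 side chain) and leaves the tertiary C4 radical 1,3-diaxial to that chain, where it adds 7-exo to the nitrile carbon; the iminyl radical is reduced and the ketimine hydrolysed to the C3 ketone, which forms the C3–C4 bond, the quaternary C4 and the seven-membered ring and sets C5, while a C5 epimer whose radical cannot reach the nitrile can return to 11 by back-transfer; the closest known reaction type is the HAT-initiated reductive cyclisation of alkene-tethered nitriles and ketones to five- and six-membered rings.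

**Step 9**
Reactants: 13 11-(tert-butyldimethylsilyloxy)-3-hydroxy-2,6,6,9-tetramethyltricyclo[5.4.0.0^2,8]undecan-5-one; 14 tigloyl chloride
Product: 15 11-(tert-butyldimethylsilyloxy)-2,6,6,9-tetramethyl-5-oxotricyclo[5.4.0.0^2,8]undecan-3-yl (E)-2-methylbut-2-enoate
Conditions: pyridine, DMAP (cat.), CH2Cl2, 0 °C → rt
Reagents that add atoms: none
Why: DMAP-catalysed acyl transfer to the only free hydroxyl (C1); the weak base and low temperature avoid β-elimination of the β-acyloxy ketone.

**Step 10**
Reactants: 15 11-(tert-butyldimethylsilyloxy)-2,6,6,9-tetramethyl-5-oxotricyclo[5.4.0.0^2,8]undecan-3-yl (E)-2-methylbut-2-enoate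
Product: 16 11-(tert-butyldimethylsilyloxy)-5-hydroxy-2,6,6,9-tetramethyltricyclo[5.4.0.0^2,8]undecan-3-yl (E)-2-methylbut-2-enoate
Conditions: (S)-2-methyl-CBS-oxazaborolidine (50 mol%), catecholborane, toluene, −40 → 0 °C; then MeOH, H2O
Reagents that add atoms: none
Why: Second Corey–Bakshi–Shibata reduction, with quaternary C4 as the large group and the ring CH2 as the small one, which gives the (R)-carbinol at C3 trans to the C1 ester by reagent control (the two faces otherwise differ only through the remote bridge); the tiglate is inert to catecholborane.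

**Step 11**
Reactants: 16 11-(tert-butyldimethylsilyloxy)-5-hydroxy-2,6,6,9-tetramethyltricyclo[5.4.0.0^2,8]undecan-3-yl (E)-2-methylbut-2-enoate; 17 isovaleryl chloride
Product: 18 11-(tert-butyldimethylsilyloxy)-2,6,6,9-tetramethyl-5-(3-methylbutanoyloxy)tricyclo[5.4.0.0^2,8]undecan-3-yl (E)-2-methylbut-2-enoate
Conditions: Et3N, DMAP, CH2Cl2, 40 °C
Reagents that add atoms: none
Why: DMAP-catalysed esterification of the hindered neopentyl-type alcohol; the trans-1,3 arrangement prevents acyl migration.

**Step 12**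
Reactants: 18 11-(tert-butyldimethylsilyloxy)-2,6,6,9-tetramethyl-5-(3-methylbutanoyloxy)tricyclo[5.4.0.0^2,8]undecan-3-yl (E)-2-methylbut-2-enoate
Product: 19 11-hydroxy-2,6,6,9-tetramethyl-5-(3-methylbutanoyloxy)tricyclo[5.4.0.0^2,8]undecan-3-yl (E)-2-methylbut-2-enoate
Conditions: HF·pyridine, THF, 0 °C → rt
Reagents that add atoms: none
Why: Fluoride-mediated cleavage of the silyl ether; both esters are inert to buffered HF.

**Step 13**
Reactants: 19 11-hydroxy-2,6,6,9-tetramethyl-5-(3-methylbutanoyloxy)tricyclo[5.4.0.0^2,8]undecan-3-yl (E)-2-methylbut-2-enoate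
Product: 21 2,6,6,9-tetramethyl-5-(3-methylbutanoyloxy)-11-oxotricyclo[5.4.0.0^2,8]undec-9-en-3-yl (E)-2-methylbut-2-enoate, via ketone 20 (not isolated)
Conditions: 2-iodoxybenzoic acid (4 equiv), DMSO, 25 → 80 °C
Reagents that add atoms: none
Why: Oxidation of the alcohol by 2-iodoxybenzoic acid and, on warming, dehydrogenation of the ketone by the same reagent; only C8 carries enolisable hydrogens (C6 is a bridgehead), so the C8=C9 enone forms and the auxiliary C9 stereocentre is erased.

**Compound list**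
1 | methyl DL-alaninate hydrochloride | CC(N)C(=O)OC.Cl | starting material
2 | methyl DL-alaninate (free base) | CC(N)C(=O)OC | intermediate
3 | methyl 2-diazopropanoate | CC(=[N+]=[N-])C(=O)OC | intermediate
4 | (R)-5-methylcyclohex-2-en-1-one | C[C@@H]1CC=CC(=O)C1 | starting material
5 | tert-butyldimethyl{[(3R)-3-methylcyclohexa-1,5-dien-1-yl]oxy}silane (cross-conjugated silyl dienol ether) | C[C@@H]1CC=CC(O[Si](C)(C)C(C)(C)C)=C1 | intermediate
6 | methyl (5R)-1-(tert-butyldimethylsilyloxy)-5,7-dimethylbicyclo[4.1.0]hept-2-ene-7-carboxylate; cyclopropane anti to the 5-methyl, ester exo (cis to the silyloxy group), 7-methyl endo | COC(=O)[C@]1(C)[C@H]2[C@H](C)CC=C[C@]21O[Si](C)(C)C(C)(C)C | intermediate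
7 | 2,3-epoxide of 6, epoxide on the face opposite the cyclopropane | COC(=O)[C@]1(C)[C@H]2[C@H](C)C[C@@H]3O[C@@H]3[C@]21O[Si](C)(C)C(C)(C)C | intermediate
8 | methyl (4R)-2-(tert-butyldimethylsilyloxy)-4,6-dimethyl-7-oxobicyclo[3.1.1]heptane-6-carboxylate; ester on the side of the C7 carbonyl bridge, 6-methyl over the C2–C4 bridge, 2-silyloxy and 4-methyl on the side of the carbonyl bridge | COC(=O)[C@]1(C)[C@@H]2C(=O)[C@H]1[C@@H](O[Si](C)(C)C(C)(C)C)C[C@H]2C | intermediate
9 | methyl (4R)-2-(tert-butyldimethylsilyloxy)-4,6-dimethyl-7-(propan-2-ylidene)bicyclo[3.1.1]heptane-6-carboxylate | COC(=O)[C@]1(C)[C@@H]2C(=C(C)C)[C@H]1[C@@H](O[Si](C)(C)C(C)(C)C)C[C@H]2C | intermediate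
10 | 3-[(4R)-2-(tert-butyldimethylsilyloxy)-4,6-dimethyl-7-(propan-2-ylidene)bicyclo[3.1.1]heptan-6-yl]-3-oxopropanenitrile | N#CCC(=O)[C@]1(C)[C@@H]2C(=C(C)C)[C@H]1[C@@H](O[Si](C)(C)C(C)(C)C)C[C@H]2C | intermediate
11 | (3R)-3-hydroxy analogue of 10 (β-hydroxy nitrile, C1 set) | N#CC[C@@H](O)[C@]1(C)[C@@H]2C(=C(C)C)[C@H]1[C@@H](O[Si](C)(C)C(C)(C)C)C[C@H]2C | intermediate
12 | 11-(tert-butyldimethylsilyloxy)-5-imino-2,6,6,9-tetramethyltricyclo[5.4.0.0^2,8]undecan-3-ol (ketimine) | O[C@@H]1CC(=N)C(C)(C)[C@@H]2[C@H]3[C@@H](O[Si](C)(C)C(C)(C)C)C[C@@H](C)[C@@H]2[C@]31C | intermediate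
13 | 11-(tert-butyldimethylsilyloxy)-3-hydroxy-2,6,6,9-tetramethyltricyclo[5.4.0.0^2,8]undecan-5-one | O[C@@H]1CC(=O)C(C)(C)[C@@H]2[C@H]3[C@@H](O[Si](C)(C)C(C)(C)C)C[C@@H](C)[C@@H]2[C@]31C | intermediate
14 | tigloyl chloride, (E)-2-methylbut-2-enoyl chloride | C/C=C(\C)C(Cl)=O | starting material
15 | 11-(tert-butyldimethylsilyloxy)-2,6,6,9-tetramethyl-5-oxotricyclo[5.4.0.0^2,8]undecan-3-yl (E)-2-methylbut-2-enoate | C/C=C(\C)C(=O)O[C@@H]1CC(=O)C(C)(C)[C@@H]2[C@H]3[C@@H](O[Si](C)(C)C(C)(C)C)C[C@@H](C)[C@@H]2[C@]31C | intermediate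
16 | 11-(tert-butyldimethylsilyloxy)-5-hydroxy-2,6,6,9-tetramethyltricyclo[5.4.0.0^2,8]undecan-3-yl (E)-2-methylbut-2-enoate (3R,5R; trans) | C/C=C(\C)C(=O)O[C@@H]1C[C@@H](O)C(C)(C)[C@@H]2[C@H]3[C@@H](O[Si](C)(C)C(C)(C)C)C[C@@H](C)[C@@H]2[C@]31C | intermediate
17 | isovaleryl chloride, 3-methylbutanoyl chloride | CC(C)CC(Cl)=O | starting material
18 | 11-(tert-butyldimethylsilyloxy)-2,6,6,9-tetramethyl-5-(3-methylbutanoyloxy)tricyclo[5.4.0.0^2,8]undecan-3-yl (E)-2-methylbut-2-enoate | C/C=C(\C)C(=O)O[C@@H]1C[C@@H](OC(=O)CC(C)C)C(C)(C)[C@@H]2[C@H]3[C@@H](O[Si](C)(C)C(C)(C)C)C[C@@H](C)[C@@H]2[C@]31C | intermediate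
19 | 11-hydroxy-2,6,6,9-tetramethyl-5-(3-methylbutanoyloxy)tricyclo[5.4.0.0^2,8]undecan-3-yl (E)-2-methylbut-2-enoate | C/C=C(\C)C(=O)O[C@@H]1C[C@@H](OC(=O)CC(C)C)C(C)(C)[C@@H]2[C@H]3[C@@H](O)C[C@@H](C)[C@@H]2[C@]31C | intermediate
20 | 2,6,6,9-tetramethyl-5-(3-methylbutanoyloxy)-11-oxotricyclo[5.4.0.0^2,8]undecan-3-yl (E)-2-methylbut-2-enoate (saturated ketone) | C/C=C(\C)C(=O)O[C@@H]1C[C@@H](OC(=O)CC(C)C)C(C)(C)[C@@H]2[C@H]3C(=O)C[C@@H](C)[C@@H]2[C@]31C | intermediate
21 | 2,6,6,9-tetramethyl-5-(3-methylbutanoyloxy)-11-oxotricyclo[5.4.0.0^2,8]undec-9-en-3-yl (E)-2-methylbut-2-enoate | C/C=C(\C)C(=O)O[C@@H]1C[C@@H](OC(=O)CC(C)C)C(C)(C)[C@@H]2[C@H]3C(=O)C=C(C)[C@@H]2[C@]31C | target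

**Step count and risks**
Total step count: 13. Longest linear sequence: 12 steps (steps 2 to 13, from 4).

Three steps most likely to fail:

Step 4 (new ring expansion). The donor–acceptor cyclopropane could open without the 1,2-shift, or the epoxide could rearrange by another path. The fallback closes the cyclobutane by C-alkylation instead of a shift, using two known reaction types. It sets out from epoxide 7, isolated cold after removal of acetone. Anhydrous fluoride (Bu4N Ph3SiF2, THF, −78 °C) removes the silyl group and opens the 2-silyloxycyclopropane ester to the C11 ester enolate and the C5 ketone (known fluoride-induced opening of such cyclopropanes). The enolate then opens the α-keto epoxide at C6 in a 4-exo alkylation of the Stork epoxide-cyclisation type, where the four-membered ring is preferred over the five-membered one, giving the hydroxy ketone F1. Silylation (TBSOTf, 2,6-lutidine) brings it back to the route at 8.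

Step 8 (new 7-exo radical closure onto the nitrile). Hydrogen-atom transfer to the hindered tetrasubstituted alkene may be slow, and hydrogen may arrive on the wrong face of C5. The fallback is polar and uses only known chemistry; it sets out from 8 and comes back at 16. A Horner–Wadsworth–Emmons reaction with dimethyl (3-oxobutan-2-yl)phosphonate (NaH, THF, reflux) gives the enone F2. Hydrogenation (H2, Pd/C) from the open face gives the methyl ketone F3. KOt-Bu closes the seven-membered ring by a Dieckmann-type Claisen condensation onto the C11 ester to give the β-diketone F4. Its dianion (lithium diisopropylamide, 2.2 equiv) is methylated at the γ-carbon C4 with MeI to give F5. Hydrogenation with RuCl2[(S)-BINAP] gives the anti (3R,5R) diol F6. One equivalent of tigloyl chloride 14 (pyridine, DMAP) acylates the less hindered C1 hydroxyl and gives 16. This path is weaker than the main route in the selective mono-acylation and in the reduction of a hindered diketone.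

Step 3 (cyclopropanation). The α-methyl carbenoid can lose a β-hydride, and the face and exo/endo selectivity may be modest.

**Further compounds**
F1 | step 4 | methyl (4R)-2-hydroxy-4,6-dimethyl-7-oxobicyclo[3.1.1]heptane-6-carboxylate | COC(=O)[C@]1(C)[C@@H]2C(=O)[C@H]1[C@@H](O)C[C@H]2C
F2 | step 8 | methyl (4R)-2-(tert-butyldimethylsilyloxy)-4,6-dimethyl-7-(3-oxobutan-2-ylidene)bicyclo[3.1.1]heptane-6-carboxylate (mixture of alkene isomers) | COC(=O)[C@]1(C)[C@@H]2C(=C(C)C(C)=O)[C@H]1[C@@H](O[Si](C)(C)C(C)(C)C)C[C@H]2C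
F3 | step 8 | methyl (4R)-2-(tert-butyldimethylsilyloxy)-4,6-dimethyl-7-(3-oxobutan-2-yl)bicyclo[3.1.1]heptane-6-carboxylate (side-chain epimers) | CC(=O)C(C)[C@@H]1[C@H]2[C@@H](O[Si](C)(C)C(C)(C)C)C[C@@H](C)[C@@H]1[C@@]2(C)C(=O)OC
F4 | step 8 | 11-(tert-butyldimethylsilyloxy)-2,6,9-trimethyltricyclo[5.4.0.0^2,8]undecane-3,5-dione (epimers at the methyl-bearing C6 locant) | O=C1CC(=O)C(C)[C@@H]2[C@H]3[C@@H](O[Si](C)(C)C(C)(C)C)C[C@@H](C)[C@@H]2[C@]31C
F5 | step 8 | 11-(tert-butyldimethylsilyloxy)-2,6,6,9-tetramethyltricyclo[5.4.0.0^2,8]undecane-3,5-dione | O=C1CC(=O)C(C)(C)[C@@H]2[C@H]3[C@@H](O[Si](C)(C)C(C)(C)C)C[C@@H](C)[C@@H]2[C@]31C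
F6 | step 8 | (3R,5R)-11-(tert-butyldimethylsilyloxy)-2,6,6,9-tetramethyltricyclo[5.4.0.0^2,8]undecane-3,5-diol | O[C@@H]1C[C@@H](O)C(C)(C)[C@@H]2[C@H]3[C@@H](O[Si](C)(C)C(C)(C)C)C[C@@H](C)[C@@H]2[C@]31C
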